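**Plan**

- Numbering (daucane): C1 quaternary C–Me (fusion), C2/C3 CH2, C4 C(OH)iPr, C5 fusion CH, C6 CH–O-isovaleryl, C7 CH2, C8(Me)–C9 epoxide, C10 CH–OAc. Rings: cyclopentane C1–C5, cycloheptane C1, C5–C10.
- Retrosynthesis: (a) acetate, epoxide and isovalerate come off and C6–OH goes back to a ketone; (b) C8=C9 is cut (ring-closing metathesis), which opens the seven-membered ring to a trans-1,2-disubstituted cyclopentane; (c) the cyclopentane is cut at C1–C2 and C4–C5 in one stroke.
- Enabling feature for (c): the tertiary carbinol C4 is β to the C6 oxygen (aldol retron C4–C5–C6=O) and C1 is the β-carbon of a C6 enone. The five-membered ring is therefore the [3+2] sum of the enone C5=C1 and the homoenolate C2–C3–C4(=O)iPr stored in 1-isopropylcyclopropanol; two acceptor-type β-carbons, C1 and C2, are joined by polarity reversal.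
- Forward: chain assembly (propiolate + acrolein, syn-carbocupration, Weinreb ketone) gives a Z-enone; the cyclopentane arises first (key step), the seven-membered ring second (metathesis), then C6 reduction, esters and epoxide.
- Stereochemistry: C10 by catalyst-controlled alkynylation; C1 from C10 (1,3-allylic strain and Felkin–Anh attack in the Z-enone); C5 and C4 in the same step (acyl trans to the larger C1 branch, zinc-chelated aldol), so the trans ring fusion is fixed before the seven-membered ring exists; C6 by C4-OH-directed hydride delivery; C8/C9 by C10-OH-directed epoxidation.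

Key step: step 7

Assumption: (S,S)-ProPhenol is taken to give the (R)-alcohol 3; if the facial sense is the reverse, the (R,R)-ligand is used.

**Route**

Step 1
Reactants: 1 methyl propiolate; 2 acrolein
Product: 3 methyl (4R)-4-hydroxyhex-5-en-2-ynoate
Conditions: (S,S)-ProPhenol (10 mol %), Me2Zn (3 equiv), Ph3PO (20 mol %), toluene, 4 °C; then H2O
Reagents that add atoms: none
Why: Dinuclear zinc–ProPhenol-catalysed 1,2-addition of the zinc alkynylide of 1 to the aldehyde of the enal, in which the chiral ligand selects the aldehyde face and so sets the carbinol that becomes C10.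

Step 2
Reactants: 3 methyl (4R)-4-hydroxyhex-5-en-2-ynoate
Product: 4 methyl (4R)-4-{[tert-butyl(dimethyl)silyl]oxy}hex-5-en-2-ynoate
Conditions: TBSCl, imidazole, DMF, 0 → 25 °C
Reagents that add atoms: tert-butyldimethylsilyl chloride, CC(C)(C)[Si](C)(C)Cl
Why: Standard silylation of the secondary alcohol, which also installs the bulky, σ*-accepting C–OSi group that later directs the C1 face.

Step 3
Reactants: 4 methyl (4R)-4-{[tert-butyl(dimethyl)silyl]oxy}hex-5-en-2-ynoate
Product: 5 methyl (2Z,4R)-4-{[tert-butyl(dimethyl)silyl]oxy}-3-methylhexa-2,5-dienoate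
Conditions: Me2CuLi (from MeLi and CuI), THF, −78 °C; then MeOH, −78 °C
Reagents that add atoms: lithium dimethylcuprate Me2CuLi, [Li+].C[Cu-]C
Why: syn-Carbocupration of the ynoate and protonation of the alkenylcopper with retention at −78 °C place methyl and H cis, so the silyloxyallyl group ends cis to the ester (Z).

Step 4
Reactants: 5 methyl (2Z,4R)-4-{[tert-butyl(dimethyl)silyl]oxy}-3-methylhexa-2,5-dienoate
Product: 6 (2Z,4R)-4-{[tert-butyl(dimethyl)silyl]oxy}-N-methoxy-N,3-dimethylhexa-2,5-dienamide
Conditions: MeNH(OMe)·HCl, iPrMgCl, THF, −20 → 0 °C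
Reagents that add atoms: N,O-dimethylhydroxylamine hydrochloride, CNOC.Cl
Why: Weinreb amide formation by aminolysis of the ester with the chloromagnesium amide, which should leave the Z double bond and the stereocentre untouched.

Step 5
Reactants: 6 (2Z,4R)-4-{[tert-butyl(dimethyl)silyl]oxy}-N-methoxy-N,3-dimethylhexa-2,5-dienamide
Product: 7 (5Z,7R)-7-{[tert-butyl(dimethyl)silyl]oxy}-2,6-dimethylnona-1,5,8-trien-4-one
Conditions: 2-methylallylmagnesium chloride, THF, −78 → −40 °C; cold pH 7 buffer
Reagents that add atoms: 2-methylallylmagnesium chloride, CC(=C)C[Mg]Cl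
Why: Weinreb ketone synthesis, in which the chelated tetrahedral magnesium intermediate stops at single addition and releases the β,γ-unsaturated ketone only on cold neutral work-up, limiting double-bond migration.

Step 6
Reactants: 8 methyl isobutyrate
Product: 9 1-(propan-2-yl)cyclopropan-1-ol
Conditions: EtMgBr (2.4 equiv), Ti(OiPr)4 (20 mol %), Et2O, 0 → 25 °C; then dilute aq H2SO4
Reagents that add atoms: ethylmagnesium bromide, CC[Mg]Br
Why: Kulinkovich cyclopropanation, in which the titanacyclopropane made from EtMgBr and Ti(OiPr)4 acts as a 1,2-dicarbanion on the ester to give the 1-substituted cyclopropanol.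

Step 7
Reactants: 7 (5Z,7R)-7-{[tert-butyl(dimethyl)silyl]oxy}-2,6-dimethylnona-1,5,8-trien-4-one; 9 1-(propan-2-yl)cyclopropan-1-ol
Product: 12 1-[(1R,2R,5S)-5-[(1R)-1-{[tert-butyl(dimethyl)silyl]oxy}prop-2-en-1-yl]-2-hydroxy-5-methyl-2-(propan-2-yl)cyclopentyl]-3-methylbut-3-en-1-one, via zinc homoenolate 10 (not isolated), via zinc enolate 11 (not isolated)
Conditions: 9 (2.2 equiv), Et2Zn (1.1 equiv), THF, 0 → 50 °C; then CuBr·SMe2 (20 mol %), BF3·OEt2 (1.2 equiv), 7, −40 → 0 °C; then H2O
Reagents that add atoms: none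
Why: Proposed new method: the zinc cyclopropoxide of 9 opens to the zinc homoenolate 10 (C2 nucleophilic, the polarity-reversed β-carbon of the isopropyl ketone), copper transfers C2 to the BF3-activated enone β-carbon C1 of 7, and the zinc enolate 11, formed regiospecifically at C5, closes at once onto the pendant ketone C4; the closest known reactions are the copper-catalysed, Lewis-acid-promoted conjugate addition of zinc homoenolates to β,β-disubstituted enones and the two-stage cyclopentane annulation by conjugate addition of an acetal Grignard reagent followed by aldol, and what is new is the tandem use of a free ketone homoenolate on an acyclic β,β-disubstituted Z-enone. The cyclopentane C1–C2–C3–C4–C5 closes by a 5-(enolexo)-exo-trig aldol. C1 is controlled by 1,3-allylic strain in the Z-enone, which holds H-10 in the enone plane so that the nucleophile enters anti to the bulky C10–OSi bond (Felkin–Anh) and gives the 1S,10R relation; at C5 the acyl group settles trans to the larger silyloxyallyl branch on C1 and cis to methyl, and since C5 is enolisable and the aldol reversible this is also the expected thermodynamic outcome; at C4 the chair-like zinc chelate of enolate and ketone oxygens (Zimmerman–Traxler) places OH cis to the acyl group and isopropyl trans to it. The step needs 1,4- over 1,2-addition with no attack on the vinyl, methallyl or ketone groups, which soft organocopper delivery to the only electron-poor alkene secures, and it needs the aldol to start from C5 and not from C7 or C3, which follows because conjugate addition generates the enolate at C5 directly.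

Step 8
Reactants: 12 1-[(1R,2R,5S)-5-[(1R)-1-{[tert-butyl(dimethyl)silyl]oxy}prop-2-en-1-yl]-2-hydroxy-5-methyl-2-(propan-2-yl)cyclopentyl]-3-methylbut-3-en-1-one
Product: 13 (1S,4R,5R,10R)-10-{[tert-butyl(dimethyl)silyl]oxy}-4-hydroxydauc-8-en-6-one
Conditions: second-generation Grubbs catalyst (10 mol %), toluene (5 mM), 80 °C
Reagents that add atoms: none
Why: Ring-closing metathesis between the C9 vinyl and C8 methallyl alkenes should close the seven-membered ring on the trans-1,2-disubstituted cyclopentane as the trisubstituted C8=C9 alkene with loss of ethene, touching no stereocentre.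

Step 9
Reactants: 13 (1S,4R,5R,10R)-10-{[tert-butyl(dimethyl)silyl]oxy}-4-hydroxydauc-8-en-6-one
Product: 14 (1S,4R,5S,6S,10R)-10-{[tert-butyl(dimethyl)silyl]oxy}dauc-8-ene-4,6-diol
Conditions: Me4NBH(OAc)3, MeCN/AcOH (1:1), −30 °C; then aq work-up
Reagents that add atoms: none
Why: Evans–Saksena reduction, in which the borohydride bound to the 4β-oxygen delivers hydride intramolecularly to the β face of the C6 ketone and should give the anti-1,3-diol with the 6α-hydroxyl (6S).

Step 10
Reactants: 14 (1S,4R,5S,6S,10R)-10-{[tert-butyl(dimethyl)silyl]oxy}dauc-8-ene-4,6-diol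
Product: 15 (1S,4R,5S,6S,10R)-10-{[tert-butyl(dimethyl)silyl]oxy}-4-hydroxydauc-8-en-6-yl 3-methylbutanoate
Conditions: 3-methylbutanoic anhydride, DMAP (cat.), Et3N, CH2Cl2, 0 → 25 °C
Reagents that add atoms: 3-methylbutanoic anhydride, CC(C)CC(=O)OC(=O)CC(C)C
Why: DMAP-catalysed acylation should take the secondary 6-OH and leave the hindered tertiary 4-OH free.

Step 11
Reactants: 15 (1S,4R,5S,6S,10R)-10-{[tert-butyl(dimethyl)silyl]oxy}-4-hydroxydauc-8-en-6-yl 3-methylbutanoate
Product: 16 (1S,4R,5S,6S,10R)-4,10-dihydroxydauc-8-en-6-yl 3-methylbutanoate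
Conditions: HF·pyridine, pyridine/THF, 0 → 25 °C
Reagents that add atoms: none
Why: Fluoride cleavage of the silyl ether (Si–F bond formation) frees the allylic 10-OH under buffered conditions that should spare the ester.

Step 12
Reactants: 16 (1S,4R,5S,6S,10R)-4,10-dihydroxydauc-8-en-6-yl 3-methylbutanoate
Product: 17 (1S,4R,5S,6S,8R,9S,10S)-8,9-epoxy-4,10-dihydroxydaucan-6-yl 3-methylbutanoate
Conditions: VO(acac)2 (5 mol %), tBuOOH (decane), CH2Cl2, 0 °C
Reagents that add atoms: tert-butyl hydroperoxide, CC(C)(C)OO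
Why: Vanadium-catalysed hydroxyl-directed epoxidation, in which the allylic 10α-OH binds the vanadium peroxide and delivers oxygen to the same α face of C8=C9, setting 8R,9S.

Step 13
Reactants: 17 (1S,4R,5S,6S,8R,9S,10S)-8,9-epoxy-4,10-dihydroxydaucan-6-yl 3-methylbutanoate
Product: 18 (1S,4R,5S,6S,8R,9S,10S)-10-acetoxy-8,9-epoxy-4-hydroxydaucan-6-yl 3-methylbutanoate
Conditions: Ac2O, DMAP (cat.), pyridine, CH2Cl2, 25 °C
Reagents that add atoms: acetic anhydride, CC(=O)OC(C)=O
Why: DMAP-catalysed acetylation of the secondary 10-OH, with the tertiary 4-OH expected to stay free under these mild conditions, gives the target.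

**Compound list**

1 | methyl propiolate | C#CC(=O)OC | starting material
2 | acrolein | C=CC=O | starting material
3 | methyl (4R)-4-hydroxyhex-5-en-2-ynoate | O[C@H](C=C)C#CC(=O)OC | intermediate
4 | methyl (4R)-4-{[tert-butyl(dimethyl)silyl]oxy}hex-5-en-2-ynoate | CC(C)(C)[Si](C)(C)O[C@H](C=C)C#CC(=O)OC | intermediate
5 | methyl (2Z,4R)-4-{[tert-butyl(dimethyl)silyl]oxy}-3-methylhexa-2,5-dienoate | CC(C)(C)[Si](C)(C)O[C@H](C=C)/C(C)=C\C(=O)OC | intermediate
6 | (2Z,4R)-4-{[tert-butyl(dimethyl)silyl]oxy}-N-methoxy-N,3-dimethylhexa-2,5-dienamide | CC(C)(C)[Si](C)(C)O[C@H](C=C)/C(C)=C\C(=O)N(C)OC | intermediate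
7 | (5Z,7R)-7-{[tert-butyl(dimethyl)silyl]oxy}-2,6-dimethylnona-1,5,8-trien-4-one | CC(C)(C)[Si](C)(C)O[C@H](C=C)/C(C)=C\C(=O)CC(C)=C | intermediate
8 | methyl isobutyrate | COC(=O)C(C)C | starting material
9 | 1-(propan-2-yl)cyclopropan-1-ol | CC(C)C1(O)CC1 | intermediate
10 | bis(4-methyl-3-oxopentyl)zinc (zinc homoenolate) | CC(C)C(=O)CC[Zn]CCC(=O)C(C)C | intermediate
11 | (4-methyl-3-oxopentyl)zinc (4Z,6S)-6-[(1R)-1-{[tert-butyl(dimethyl)silyl]oxy}prop-2-en-1-yl]-2,6,10-trimethyl-9-oxoundeca-1,4-dien-4-olate (zinc enolate at C5=C6) | CC(C)(C)[Si](C)(C)O[C@H](C=C)[C@@](C)(CCC(=O)C(C)C)/C=C(\O[Zn]CCC(=O)C(C)C)CC(C)=C | intermediate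
12 | 1-[(1R,2R,5S)-5-[(1R)-1-{[tert-butyl(dimethyl)silyl]oxy}prop-2-en-1-yl]-2-hydroxy-5-methyl-2-(propan-2-yl)cyclopentyl]-3-methylbut-3-en-1-one | CC(C)(C)[Si](C)(C)O[C@H](C=C)[C@@]1(C)CC[C@@](O)(C(C)C)[C@@H]1C(=O)CC(C)=C | intermediate
13 | (1S,4R,5R,10R)-10-{[tert-butyl(dimethyl)silyl]oxy}-4-hydroxydauc-8-en-6-one (daucane numbering; trans-fused) | CC(C)(C)[Si](C)(C)O[C@@H]1C=C(C)CC(=O)[C@@H]2[C@]1(C)CC[C@@]2(O)C(C)C | intermediate
14 | (1S,4R,5S,6S,10R)-10-{[tert-butyl(dimethyl)silyl]oxy}dauc-8-ene-4,6-diol | CC(C)(C)[Si](C)(C)O[C@@H]1C=C(C)C[C@H](O)[C@@H]2[C@]1(C)CC[C@@]2(O)C(C)C | intermediate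
15 | (1S,4R,5S,6S,10R)-10-{[tert-butyl(dimethyl)silyl]oxy}-4-hydroxydauc-8-en-6-yl 3-methylbutanoate | CC(C)(C)[Si](C)(C)O[C@@H]1C=C(C)C[C@H](OC(=O)CC(C)C)[C@@H]2[C@]1(C)CC[C@@]2(O)C(C)C | intermediate
16 | (1S,4R,5S,6S,10R)-4,10-dihydroxydauc-8-en-6-yl 3-methylbutanoate | O[C@@H]1C=C(C)C[C@H](OC(=O)CC(C)C)[C@@H]2[C@]1(C)CC[C@@]2(O)C(C)C | intermediate
17 | (1S,4R,5S,6S,8R,9S,10S)-8,9-epoxy-4,10-dihydroxydaucan-6-yl 3-methylbutanoate | O[C@@H]1[C@@H]2O[C@]2(C)C[C@H](OC(=O)CC(C)C)[C@@H]2[C@]1(C)CC[C@@]2(O)C(C)C | intermediate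
18 | (1S,4R,5S,6S,8R,9S,10S)-10-acetoxy-8,9-epoxy-4-hydroxydaucan-6-yl 3-methylbutanoate (CNP0137153.1) | CC(=O)O[C@@H]1[C@@H]2O[C@]2(C)C[C@H](OC(=O)CC(C)C)[C@@H]2[C@]1(C)CC[C@@]2(O)C(C)C | target

**Step count**

Total: 13 steps. Longest linear sequence: 12 steps (steps 1–5 and 7–13; step 6 is a one-step side branch).

**Steps most likely to fail**

Step 7. Copper transfer to the hindered β,β-disubstituted carbon may be slow. The enone may then isomerise from Z to E, which removes the 1,3-allylic-strain control of the C1 face, or the enolate may be quenched before ring closure. The fallback sets out from 7 and 9, uses known radical chemistry in two stages, and comes back at 12. Catalytic Mn(acac)3 (a trivalent manganese oxidant) in iPrOH at 25 °C opens 9 to the β-keto alkyl radical, whose Giese addition to C1 of 7 should give the 1,6-diketone (6S)-6-[(1R)-1-{[tert-butyl(dimethyl)silyl]oxy}prop-2-en-1-yl]-2,6,10-trimethylundec-10-ene-3,8-dione F1. A separate aldol cyclisation under reversible conditions (catalytic KOtBu, tBuOH/THF, 0 °C), for which the all-trans cyclopentanol is the expected thermodynamic product, should then give 12.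

Step 8. The catalyst may load poorly at the vinyl group, which is flanked by the silyl ether and the quaternary carbon, and ruthenium hydride species may move the methallyl double bond into conjugation with the ketone. The fallback sets out from 12 and comes back at 13. HF·pyridine first removes the silyl group to give 1-[(1R,2R,5S)-2-hydroxy-5-[(1R)-1-hydroxyprop-2-en-1-yl]-5-methyl-2-(propan-2-yl)cyclopentyl]-3-methylbut-3-en-1-one F2. Ring-closing metathesis of F2 with the second-generation Hoveyda–Grubbs catalyst, now at a less hindered vinyl group with a free allylic hydroxyl, should give (1S,4R,5R,10R)-4,10-dihydroxydauc-8-en-6-one F3. Selective silylation of the secondary allylic hydroxyl (TBSOTf, 2,6-lutidine, CH2Cl2, −78 °C) returns to 13.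

Step 1. Acrolein may polymerise or undergo conjugate addition, and enantioface selection at this small enal may be incomplete. The fallback sets out from 1 and 2 and comes back at 3. Lithiated 1 (LiHMDS, THF, −78 °C) adds to 2 to give racemic methyl 4-hydroxyhex-5-en-2-ynoate F4. Sharpless kinetic resolution (Ti(OiPr)4, D-(−)-diisopropyl tartrate, tBuOOH, 4 Å sieves, CH2Cl2, −20 °C, stopped a little past half conversion) should epoxidise the vinyl group of the (S)-enantiomer and leave the (R)-alcohol 3.

**Further compounds**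

F1 | step 7 | (6S)-6-[(1R)-1-{[tert-butyl(dimethyl)silyl]oxy}prop-2-en-1-yl]-2,6,10-trimethylundec-10-ene-3,8-dione | CC(C)(C)[Si](C)(C)O[C@H](C=C)[C@@](C)(CCC(=O)C(C)C)CC(=O)CC(C)=C
F2 | step 8 | 1-[(1R,2R,5S)-2-hydroxy-5-[(1R)-1-hydroxyprop-2-en-1-yl]-5-methyl-2-(propan-2-yl)cyclopentyl]-3-methylbut-3-en-1-one | O[C@H](C=C)[C@@]1(C)CC[C@@](O)(C(C)C)[C@@H]1C(=O)CC(C)=C
F3 | step 8 | (1S,4R,5R,10R)-4,10-dihydroxydauc-8-en-6-one | O[C@@H]1C=C(C)CC(=O)[C@@H]2[C@]1(C)CC[C@@]2(O)C(C)C
F4 | step 1 | racemic methyl 4-hydroxyhex-5-en-2-ynoate | OC(C=C)C#CC(=O)OC
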